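The readings come from a simulation with made-up constants; noise was put on by code.

A one-step world turns substrate and partner into product until one charge has reacted, but this flask, whose first readings are the beta run, does not read like that.

the same everywhere: substrate 0.10 M (fed, over 10 s)

| flask | partner | protic impurity | remark | time |
|---|---|---|---|---|
| beta | 0.080 M | 5 mM | the very flask that is asked about, followed so far |  |
| flask | 0.0800 M | 5.00 mM |  | 8.0 min |

beta run (percent of the substrate charged)

| time / s | substrate / % | product / % | intermediate C / % |
|---|---|---|---|
| 10.0 | 59.3 | 2.5 | 24.6 |
| 15.0 | 56.6 | 5.8 | 23.5 |
| 25.0 | 55.8 | 8.5 | 22.3 |
| 40.0 | 54.0 | 10.3 | 21.2 |

(standard deviation of a reading: 0.3 percentage points)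

- what was read earlier has a scatter of 0.3 percentage points, one standard deviation
- the reaction counts as stopped when no species that holds the substrate changes by six tenths of a point or more over the second half of the time

- which holds at 8.0 min: what has brought the reaction to rest, or that it has not come to rest (forward and back rates have come level / all of the substrate has reacted / it is still moving / the partner has run out first)
- conversion of substrate at 8.0 min
- amount of product at 8.0 min, in percent of the substrate charged
- amount of intermediate C at 8.0 min, in percent of the substrate charged
- amount of intermediate A at 8.0 min, in percent of the substrate charged
- amount of product if the flask were left three thousand times as long, in percent of the substrate charged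

Product is creeping towards a plateau while substrate and intermediate C sink slowly together, their ratio holding nearly steady. So these look like forms in pre-equilibrium, and the useful number is one in which time drops out: a forward rate divided by its back rate, which is one when the rates are level.

Suppose intermediate C holds two partners, every other form holds one, and protic impurity takes one each. Free partner b is then the partner charge less the impurity charge, less the substrate charge times the sum of two fractions: that of substrate reacted and that standing as intermediate C. Two partner-taking steps, once level, make intermediate C over substrate proportional to b squared, so the balance quotient Q, that ratio divided by b squared, holds no time.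

The mean of the beta readings from 15.0 s to 40.0 s gives a ratio of 0.403 and b of 8.13 mM, hence Q of 6090 M⁻², a reading that carries their scatter. Going by the nearly steady ratio in the readings, my own reckoning expects this flask to rest by level rates at 8.0 min, with that ratio little changed.

The forecast, reading “a fast-equilibrated pool that slowly feeds product”, states that forward and back rates have come level, with conversion 47.5%, product 12.8%, intermediate C 20.5%, intermediate A 14.2% and product 13.2% in the long run.

In the flask forward and back rates have come level, with conversion 46.0%, product 11.6%, intermediate C 20.7%, intermediate A 9.91% and product 11.6% in the long run.

    intermediate A ⇌ intermediate B (K = 0.390, k = 0.670 s⁻¹)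
    substrate + partner ⇌ intermediate A (K = 22.0 M⁻¹, k = 13.0 M⁻¹ s⁻¹)
    partner + intermediate A ⇌ intermediate C (K = 250 M⁻¹, k = 36.0 M⁻¹ s⁻¹)
    partner + protic impurity → quenched reagent (k = 8.30 M⁻¹ s⁻¹)
    intermediate B ⇌ product (K = 3.00, k = 0.220 s⁻¹)

In this flask at 8.00 min, partner + intermediate A and intermediate C relax by that step alone with a half-life of 0.866 s, far shorter than the 8.0 min of the run, and up to that time back turnover reaches 99.5% of forward from intermediate A to intermediate B and 97% from intermediate B to product. The result's figures leave b at 8.34 mM, so Q gives intermediate C over substrate of 0.424 against 0.383 found. In the neighbour flask with 0.040 M of substrate, partner left at 27.2% of its charge is 21.7 mM, so Q gives 2.87; the computed neighbour holds 2.60.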